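**Plan**
1. The cyclohexene ring C3a–C4–C5–C6=C7–C7a of the tetrahydroindene is a Diels–Alder retron: C3a/C4 are the dienophile carbons, C5/C7a the diene termini. Cutting C4–C5 and C3a–C7a opens both rings to the acyclic hexaene acid 28, in which quaternary C5 is an sp2 diene terminus (chain C10).
2. In 28 the bond from that terminus to the side chain (chain C10–C11) is an sp2–sp2 bond between two dienes; it is cut next, giving dienyl iodide acid 20 and dienylstannane 27.
3. 20 is built linearly in two directions from methyl (R)-3-hydroxy-2-methylpropanoate: the C7 side by Wittig, Corey–Fuchs and hydrozirconation–iodination, the C5 side by Still–Gennari and tandem oxidation–Wittig. 27 comes from cinnamaldehyde by Corey–Fuchs and carboalumination.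
4. Forward, the Stille coupling of 20 and 27 completes the chain; on heating in the same flask the six-membered ring forms by [4+2] cycloaddition and the five-membered ring closes with it, trans-fused.
5. Only chain C6 (indene C1) is a purchased stereocentre. C3a, C4, C5 and C7a follow from the (2E) and (9E) geometries, the endo-CO2H transition state and A(1,3) strain between H-6 and the C8 methyl.

Key step: step 18

Remark: chain locants C1–C14 are those of hexaene acid 28 and ring locants those of 1H-indene; salts that are only protonated or hydrolysed in the aqueous work-up (aluminium alkoxides, the lithium carboxylate of step 13, the lithium acetylide of step 15) are treated as part of the work-up.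

Step 1
Reactants: 1 methyl (R)-3-hydroxy-2-methylpropanoate
Product: 2 methyl (R)-3-[(tert-butyldimethylsilyl)oxy]-2-methylpropanoate
Conditions: TBSCl, imidazole, CH2Cl2, 0 °C to rt
Reagents that add atoms: tert-butyldimethylsilyl chloride, CC(C)(C)[Si](C)(C)Cl
Why: Imidazole-promoted silylation of the primary alcohol, which leaves the α-stereocentre untouched.

Step 2
Reactants: 2 methyl (R)-3-[(tert-butyldimethylsilyl)oxy]-2-methylpropanoate
Product: 3 (R)-3-[(tert-butyldimethylsilyl)oxy]-2-methylpropanal
Conditions: i-Bu2AlH (1.1 equiv), CH2Cl2, −78 °C; MeOH, then aq. potassium sodium tartrate; used at once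
Reagents that add atoms: none
Why: Partial ester reduction, in which the tetrahedral aluminium hemiacetal persists at −78 °C and releases the aldehyde only on work-up, so that over-reduction and α-epimerisation should be avoided.

Step 3
Reactants: 3 (R)-3-[(tert-butyldimethylsilyl)oxy]-2-methylpropanal
Product: 4 (2E,4S)-5-[(tert-butyldimethylsilyl)oxy]-2,4-dimethylpent-2-enal
Conditions: Ph3P=C(CH3)CHO (1.3 equiv), toluene, 90 °C
Reagents that add atoms: 2-(triphenylphosphoranylidene)propanal, CC(C=O)=P(c1ccccc1)(c1ccccc1)c1ccccc1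
Why: Wittig olefination with a stabilised formyl ylide, which is neutral (no epimerisation at C4), gives the (E)-trisubstituted enal, and reacts much more slowly with the conjugated product than with 3.

Step 4
Reactants: 4 (2E,4S)-5-[(tert-butyldimethylsilyl)oxy]-2,4-dimethylpent-2-enal
Product: 5 tert-butyl{[(2S,3E)-6,6-dibromo-2,4-dimethylhexa-3,5-dien-1-yl]oxy}dimethylsilane
Conditions: CBr4, PPh3, Zn dust, CH2Cl2, rt (ylide preformed); then 4, 0 °C to rt
Reagents that add atoms: carbon tetrabromide, BrC(Br)(Br)Br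
Why: First stage of the Corey–Fuchs homologation, in which the dibromomethylene ylide made in the flask olefinates the enal under non-basic conditions.

Step 5
Reactants: 5 tert-butyl{[(2S,3E)-6,6-dibromo-2,4-dimethylhexa-3,5-dien-1-yl]oxy}dimethylsilane
Product: 7 tert-butyl{[(2S,3E)-2,4-dimethylhept-3-en-5-yn-1-yl]oxy}dimethylsilane, via lithium acetylide 6 (not isolated)
Conditions: n-BuLi (2.2 equiv), THF, −78 °C; MeI (5 equiv), −78 °C to rt
Reagents that add atoms: iodomethane, CI
Why: Second stage of the Corey–Fuchs sequence: bromine–lithium exchange and Fritsch–Buttenberg–Wiechell rearrangement give the lithium acetylide, which iodomethane methylates on carbon.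

Step 6
Reactants: 7 tert-butyl{[(2S,3E)-2,4-dimethylhept-3-en-5-yn-1-yl]oxy}dimethylsilane
Product: 9 tert-butyl{[(2S,3E,5E)-6-iodo-2,4-dimethylhepta-3,5-dien-1-yl]oxy}dimethylsilane, via alkenylzirconocene chloride 8 (not isolated)
Conditions: Cp2Zr(H)Cl (2.2 equiv), THF, rt to 45 °C, dark; I2, THF, 0 °C
Reagents that add atoms: iodine, II
Why: Syn hydrozirconation of the methyl-capped enyne, in which excess Cp2Zr(H)Cl equilibrates the regioisomers towards zirconium on the less hindered methyl-bearing carbon, followed by iodinolysis of the C–Zr bond with retention, should set the (5E)-2-iodoalkene.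

Step 7
Reactants: 9 tert-butyl{[(2S,3E,5E)-6-iodo-2,4-dimethylhepta-3,5-dien-1-yl]oxy}dimethylsilane
Product: 10 (2S,3E,5E)-6-iodo-2,4-dimethylhepta-3,5-dien-1-ol
Conditions: HF·pyridine, pyridine, THF, 0 °C to rt
Reagents that add atoms: none
Why: Fluoride-driven cleavage of the primary silyl ether under buffered conditions that leave the iododiene intact.

Step 8
Reactants: 10 (2S,3E,5E)-6-iodo-2,4-dimethylhepta-3,5-dien-1-ol
Product: 11 (2S,3E,5E)-6-iodo-2,4-dimethylhepta-3,5-dienal
Conditions: Dess–Martin periodinane, NaHCO3, CH2Cl2, 0 °C; used crude at once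
Reagents that add atoms: none
Why: Dess–Martin oxidation under buffered, non-enolising conditions should give the α-stereogenic β,γ-unsaturated aldehyde without epimerisation or migration of the double bond into conjugation.

Step 9
Reactants: 12 methyl 2-[bis(2,2,2-trifluoroethoxy)phosphoryl]acetate
Product: 14 methyl 2-[bis(2,2,2-trifluoroethoxy)phosphoryl]butanoate, via potassium enolate 13 (not isolated)
Conditions: KOtBu (1.0 equiv), THF, 0 °C; EtI, 0 °C to rt
Reagents that add atoms: iodoethane, CCI
Why: C-alkylation of the stabilised phosphonoacetate anion with a primary iodide, with one equivalent of base to limit dialkylation.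

Step 10
Reactants: 11 (2S,3E,5E)-6-iodo-2,4-dimethylhepta-3,5-dienal; 14 methyl 2-[bis(2,2,2-trifluoroethoxy)phosphoryl]butanoate
Product: 16 methyl (2Z,4S,5E,7E)-2-ethyl-8-iodo-4,6-dimethylnona-2,5,7-trienoate, via potassium phosphonate enolate 15 (not isolated)
Conditions: 14 (1.3 equiv), KN(SiMe3)2 (1.2 equiv), 18-crown-6, THF, −78 °C; then 11, −78 °C
Reagents that add atoms: none
Why: Still–Gennari olefination, in which the electron-poor trifluoroethyl phosphonate and the crown-separated potassium enolate make elimination from the kinetic adduct fast and irreversible, should give the (Z)-enoate (ester cis to the C4 chain, the geometry the later five-membered ring needs), while −78 °C and the absence of excess base protect the C4 stereocentre.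

Step 11
Reactants: 16 methyl (2Z,4S,5E,7E)-2-ethyl-8-iodo-4,6-dimethylnona-2,5,7-trienoate
Product: 17 (2Z,4S,5E,7E)-2-ethyl-8-iodo-4,6-dimethylnona-2,5,7-trien-1-ol
Conditions: i-Bu2AlH (2.5 equiv), CH2Cl2, −78 °C; aq. potassium sodium tartrate
Reagents that add atoms: none
Why: 1,2-Reduction of the enoate to the allylic alcohol, which keeps the olefin geometry and tolerates the vinyl iodide.

Step 12
Reactants: 17 (2Z,4S,5E,7E)-2-ethyl-8-iodo-4,6-dimethylnona-2,5,7-trien-1-ol
Product: 19 ethyl (2E,4Z,6S,7E,9E)-4-ethyl-10-iodo-2,6,8-trimethylundeca-2,4,7,9-tetraenoate, via Z-enal 18 (not isolated)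
Conditions: activated MnO2 (15 equiv), Ph3P=C(CH3)CO2Et (1.5 equiv), CH2Cl2, rt to 35 °C, dark
Reagents that add atoms: ethyl 2-(triphenylphosphoranylidene)propanoate, CCOC(=O)C(C)=P(c1ccccc1)(c1ccccc1)c1ccccc1
Why: Tandem allylic oxidation–Wittig olefination, in which the strained (Z)-enal is trapped by the stabilised ylide as it forms and so cannot isomerise, and the stabilised ylide gives the (2E)-enoate.

Step 13
Reactants: 19 ethyl (2E,4Z,6S,7E,9E)-4-ethyl-10-iodo-2,6,8-trimethylundeca-2,4,7,9-tetraenoate
Product: 20 (2E,4Z,6S,7E,9E)-4-ethyl-10-iodo-2,6,8-trimethylundeca-2,4,7,9-tetraenoic acid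
Conditions: LiOH·H2O, THF/MeOH/H2O, rt to 35 °C; 1 M HCl to pH 3, 0 °C; stored cold and used promptly
Reagents that add atoms: lithium hydroxide, [Li+].[OH-]
Why: Saponification is placed here because the ester is still an unhindered conjugated one (after the cycloaddition it would sit on a quaternary carbon), and the conditions are too mild to enolise C6 or to start cycloaddition of the iododiene.

Step 14
Reactants: 21 (E)-cinnamaldehyde
Product: 22 [(1E)-4,4-dibromobuta-1,3-dien-1-yl]benzene
Conditions: CBr4, PPh3, Zn dust, CH2Cl2, rt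
Reagents that add atoms: carbon tetrabromide, BrC(Br)(Br)Br
Why: Corey–Fuchs dibromo-olefination of an enal with the ylide made in the flask.

Step 15
Reactants: 22 [(1E)-4,4-dibromobuta-1,3-dien-1-yl]benzene
Product: 23 [(E)-but-1-en-3-yn-1-yl]benzene
Conditions: n-BuLi (2.1 equiv), THF, −78 °C; H2O
Reagents that add atoms: none
Why: Bromine–lithium exchange and Fritsch–Buttenberg–Wiechell rearrangement give the lithium acetylide, which is protonated on quenching (second stage of the Corey–Fuchs alkyne synthesis).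

Step 16
Reactants: 23 [(E)-but-1-en-3-yn-1-yl]benzene
Product: 25 [(1E,3E)-4-iodo-3-methylbuta-1,3-dien-1-yl]benzene, via alkenylalane 24 (not isolated)
Conditions: Me3Al (2.5 equiv), Cp2ZrCl2 (0.25 equiv), CH2Cl2, 0 °C to rt; I2, THF, −30 to 0 °C
Reagents that add atoms: trimethylaluminium, C[Al](C)C; iodine, II
Why: Negishi zirconium-catalysed carboalumination adds methyl and aluminium syn across the terminal alkyne with methyl on the internal carbon (conjugated enynes are good substrates), and iodinolysis with retention should give the (E)-iodide.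

Step 17
Reactants: 25 [(1E,3E)-4-iodo-3-methylbuta-1,3-dien-1-yl]benzene
Product: 27 tributyl[(1E,3E)-2-methyl-4-phenylbuta-1,3-dien-1-yl]stannane, via dienyllithium 26 (not isolated)
Conditions: t-BuLi (2.1 equiv), Et2O, −78 °C; Bu3SnCl, −78 °C to rt
Reagents that add atoms: tributyltin chloride, CCCC[Sn](Cl)(CCCC)CCCC
Why: Iodine–lithium exchange and stannylation of the alkenyllithium both proceed with retention of the olefin geometry.

Step 18
Reactants: 20 (2E,4Z,6S,7E,9E)-4-ethyl-10-iodo-2,6,8-trimethylundeca-2,4,7,9-tetraenoic acid; 27 tributyl[(1E,3E)-2-methyl-4-phenylbuta-1,3-dien-1-yl]stannane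
Product: 29 zyggomphic acid B [(1R,3aR,4R,5S,7aS)-3-ethyl-1,4,5,7-tetramethyl-5-[(1E,3E)-2-methyl-4-phenylbuta-1,3-dien-1-yl]-3a,4,5,7a-tetrahydro-1H-indene-4-carboxylic acid], via hexaene acid 28 (not isolated)
Conditions: 27 (1.3 equiv), Pd2(dba)3 (5 mol %), AsPh3 (40 mol %), degassed DMF, rt, dark; then dilution with toluene, BHT, 110 °C
Reagents that add atoms: none
Why: Oxidative addition of zerovalent palladium into the C10–I bond of 20, transmetalation of the dienyl group from tin and reductive elimination form the C10–C11 bond with retention of both olefin geometries (Stille coupling; closest precedent is the coupling of 2-iodoalk-2-enes with alkenylstannanes under Pd2(dba)3/AsPh3), so that C10, the later quaternary C5, is still the sp2 terminus of the C7=C8–C9=C10 diene in hexaene 28. On heating, 28 should undergo an intramolecular Diels–Alder reaction of the 1,3,8-nonatriene type with a terminally activated dienophile: the six-membered ring closes by a concerted suprafacial [4+2] addition of that diene to the C2=C3 double bond, and the five-membered ring closes in the same act as the fused ring spanned by the three-atom tether C4=C5–C6 (bond C3–C7), the (4Z) geometry holding C3 next to C7. The (2E) dienophile geometry fixes CO2H cis to H-3a, the (9E) geometry puts the C10 methyl inside and C11 outside, the endo-CO2H transition state with the tether anti to the diene gives the trans ring fusion (H-3a trans to H-7a) and the C5 side chain cis to CO2H, and the C6 stereocentre selects the diene face because its hydrogen must eclipse the C8 methyl (A(1,3) strain), which sends the dienophile to the face anti to the C6 methyl (C1 methyl cis to H-7a). The step needs coupling before any cycloaddition of 20 itself (secured by coupling at room temperature), periselectivity for the C7–C10 diene (the only diene–dienophile pair joined by a three-atom tether), endo over exo selectivity (secondary overlap with CO2H and the rigid olefinic tether) and facial selectivity (secured by the C8 methyl).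

**Compound list**
1 | methyl (R)-3-hydroxy-2-methylpropanoate | COC(=O)[C@H](C)CO | starting material
2 | methyl (R)-3-[(tert-butyldimethylsilyl)oxy]-2-methylpropanoate | COC(=O)[C@H](C)CO[Si](C)(C)C(C)(C)C | intermediate
3 | (R)-3-[(tert-butyldimethylsilyl)oxy]-2-methylpropanal | O=C[C@H](C)CO[Si](C)(C)C(C)(C)C | intermediate
4 | (2E,4S)-5-[(tert-butyldimethylsilyl)oxy]-2,4-dimethylpent-2-enal | CC(C)(C)[Si](C)(C)OC[C@@H](C)/C=C(\C)C=O | intermediate
5 | tert-butyl{[(2S,3E)-6,6-dibromo-2,4-dimethylhexa-3,5-dien-1-yl]oxy}dimethylsilane | CC(C)(C)[Si](C)(C)OC[C@@H](C)/C=C(\C)C=C(Br)Br | intermediate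
6 | [(3E,5S)-6-[(tert-butyldimethylsilyl)oxy]-3,5-dimethylhex-3-en-1-yn-1-yl]lithium | CC(C)(C)[Si](C)(C)OC[C@@H](C)/C=C(\C)C#C[Li] | intermediate (not isolated)
7 | tert-butyl{[(2S,3E)-2,4-dimethylhept-3-en-5-yn-1-yl]oxy}dimethylsilane | CC(C)(C)[Si](C)(C)OC[C@@H](C)/C=C(\C)C#CC | intermediate
8 | chlorobis(cyclopentadienyl)[(2E,4E,6S)-7-[(tert-butyldimethylsilyl)oxy]-4,6-dimethylhepta-2,4-dien-2-yl]zirconium | CC(C)(C)[Si](C)(C)OC[C@@H](C)/C=C(\C)/C=C(\C)[Zr](Cl)(C1C=CC=C1)C1C=CC=C1 | intermediate (not isolated)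
9 | tert-butyl{[(2S,3E,5E)-6-iodo-2,4-dimethylhepta-3,5-dien-1-yl]oxy}dimethylsilane | CC(C)(C)[Si](C)(C)OC[C@@H](C)/C=C(\C)/C=C(\C)I | intermediate
10 | (2S,3E,5E)-6-iodo-2,4-dimethylhepta-3,5-dien-1-ol | OC[C@@H](C)/C=C(\C)/C=C(\C)I | intermediate
11 | (2S,3E,5E)-6-iodo-2,4-dimethylhepta-3,5-dienal | O=C[C@@H](C)/C=C(\C)/C=C(\C)I | intermediate
12 | methyl 2-[bis(2,2,2-trifluoroethoxy)phosphoryl]acetate | COC(=O)CP(=O)(OCC(F)(F)F)OCC(F)(F)F | starting material
13 | potassium enolate of 12 | [K+].COC([O-])=CP(=O)(OCC(F)(F)F)OCC(F)(F)F | intermediate (not isolated)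
14 | methyl 2-[bis(2,2,2-trifluoroethoxy)phosphoryl]butanoate (racemic) | CCC(C(=O)OC)P(=O)(OCC(F)(F)F)OCC(F)(F)F | intermediate
15 | potassium enolate of 14 | [K+].CCC(=C([O-])OC)P(=O)(OCC(F)(F)F)OCC(F)(F)F | intermediate (not isolated)
16 | methyl (2Z,4S,5E,7E)-2-ethyl-8-iodo-4,6-dimethylnona-2,5,7-trienoate | COC(=O)/C(CC)=C\[C@@H](C)/C=C(\C)/C=C(\C)I | intermediate
17 | (2Z,4S,5E,7E)-2-ethyl-8-iodo-4,6-dimethylnona-2,5,7-trien-1-ol | OC/C(CC)=C\[C@@H](C)/C=C(\C)/C=C(\C)I | intermediate
18 | (2Z,4S,5E,7E)-2-ethyl-8-iodo-4,6-dimethylnona-2,5,7-trienal | O=C/C(CC)=C\[C@@H](C)/C=C(\C)/C=C(\C)I | intermediate (not isolated)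
19 | ethyl (2E,4Z,6S,7E,9E)-4-ethyl-10-iodo-2,6,8-trimethylundeca-2,4,7,9-tetraenoate | CCOC(=O)/C(C)=C/C(CC)=C\[C@@H](C)/C=C(\C)/C=C(\C)I | intermediate
20 | (2E,4Z,6S,7E,9E)-4-ethyl-10-iodo-2,6,8-trimethylundeca-2,4,7,9-tetraenoic acid | OC(=O)/C(C)=C/C(CC)=C\[C@@H](C)/C=C(\C)/C=C(\C)I | intermediate
21 | (E)-cinnamaldehyde | O=C/C=C/c1ccccc1 | starting material
22 | [(1E)-4,4-dibromobuta-1,3-dien-1-yl]benzene | BrC(Br)=C/C=C/c1ccccc1 | intermediate
23 | [(E)-but-1-en-3-yn-1-yl]benzene | C#C/C=C/c1ccccc1 | intermediate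
24 | dimethyl[(1E,3E)-2-methyl-4-phenylbuta-1,3-dien-1-yl]alumane | C[Al](C)/C=C(C)/C=C/c1ccccc1 | intermediate (not isolated)
25 | [(1E,3E)-4-iodo-3-methylbuta-1,3-dien-1-yl]benzene | I/C=C(C)/C=C/c1ccccc1 | intermediate
26 | [(1E,3E)-2-methyl-4-phenylbuta-1,3-dien-1-yl]lithium | [Li]/C=C(C)/C=C/c1ccccc1 | intermediate (not isolated)
27 | tributyl[(1E,3E)-2-methyl-4-phenylbuta-1,3-dien-1-yl]stannane | CCCC[Sn](CCCC)(CCCC)/C=C(C)/C=C/c1ccccc1 | intermediate
28 | (2E,4Z,6S,7E,9E,11E,13E)-4-ethyl-2,6,8,10,12-pentamethyl-14-phenyltetradeca-2,4,7,9,11,13-hexaenoic acid | OC(=O)/C(C)=C/C(CC)=C\[C@@H](C)/C=C(\C)/C=C(\C)/C=C(\C)/C=C/c1ccccc1 | intermediate (not isolated)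
29 | zyggomphic acid B, (1R,3aR,4R,5S,7aS)-3-ethyl-1,4,5,7-tetramethyl-5-[(1E,3E)-2-methyl-4-phenylbuta-1,3-dien-1-yl]-3a,4,5,7a-tetrahydro-1H-indene-4-carboxylic acid | CCC1=C[C@@H](C)[C@@H]2C(C)=C[C@](C)(/C=C(C)/C=C/c3ccccc3)[C@](C)(C(=O)O)[C@@H]12 | target

**Step count and risks**
Total step count: 18. Longest linear sequence: 13 steps (1–8, 10–13 and 18) from 1.

Steps most likely to fail:

1. Step 18. The free acid may protodestannylate 27 before transmetalation. The thermal cycloaddition may also be slow enough at 110 °C for a [1,5]-hydrogen shift in the (4Z)-dienoic acid or for exo cyclisation to compete. The fallback sets out from ester 19 and moves the activation from heat to a Lewis acid. Stille coupling of 19 with 27 (Pd2(dba)3, AsPh3, DMF, rt) should give ethyl (2E,4Z,6S,7E,9E,11E,13E)-4-ethyl-2,6,8,10,12-pentamethyl-14-phenyltetradeca-2,4,7,9,11,13-hexaenoate F1, isolated cold. Me2AlCl in CH2Cl2 at −78 to −20 °C should then promote the endo cycloaddition to the bicyclic ethyl ester F2. Because this ester sits on a quaternary carbon and resists hydrolysis, it is reduced with LiAlH4 to the primary alcohol F3, oxidised with Dess–Martin periodinane to the aldehyde F4, and oxidised further with NaClO2/NaH2PO4/2-methylbut-2-ene. The fallback comes back to the route at 29.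

2. Step 6. Zirconium hydride may add with the wrong regiochemistry (zirconium next to the alkenyl group), or the regioisomers may not equilibrate fully. The fallback sets out from 7 and uses electronic instead of steric control. Copper-catalysed formal hydroboration (CuCl, NaOtBu, Xantphos, B2pin2, MeOH, THF) places copper on the alkyne carbon next to the alkenyl group and boron syn on the methyl-bearing carbon. After protonation this should give the dienylboronate tert-butyl{[(2S,3E,5Z)-2,4-dimethyl-6-(4,4,5,5-tetramethyl-1,3,2-dioxaborolan-2-yl)hepta-3,5-dien-1-yl]oxy}dimethylsilane F5 (boron trans to C4). Ipso-iododeboronation with N-iodosuccinimide in MeCN, with retention, comes back to the route at 9.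

3. Step 10. The basic phosphonate enolate may epimerise aldehyde 11 at C2, or Z selectivity may erode with the α-ethyl reagent. The fallback sets out from 7, before the iodide exists, so that palladium chemistry can be used and the Z geometry comes from stereospecific substitutions. HF·pyridine gives (2S,3E)-2,4-dimethylhept-3-en-5-yn-1-ol F6, and Dess–Martin oxidation gives (2S,3E)-2,4-dimethylhept-3-en-5-ynal F7. Neutral Corey–Fuchs olefination (CBr4, PPh3, Zn) gives (3S,4E)-1,1-dibromo-3,5-dimethylocta-1,4-dien-6-yne F8. A trans-selective Negishi coupling with EtZnBr and PdCl2(DPEphos) replaces the bromine trans to the chain and should give (4E,6S,7Z)-8-bromo-4,6-dimethyldeca-4,7-dien-2-yne F9. Bromine–lithium exchange (t-BuLi, −78 °C, retention) and trapping with paraformaldehyde give (2Z,4S,5E)-2-ethyl-4,6-dimethylnona-2,5-dien-7-yn-1-ol F10. Hydrozirconation–iodination as in step 6, with one extra equivalent of Cp2Zr(H)Cl for the hydroxyl, comes back to the route at 17.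

**Further compounds**
F1 | step 18 | ethyl (2E,4Z,6S,7E,9E,11E,13E)-4-ethyl-2,6,8,10,12-pentamethyl-14-phenyltetradeca-2,4,7,9,11,13-hexaenoate | CCOC(=O)/C(C)=C/C(CC)=C\[C@@H](C)/C=C(\C)/C=C(\C)/C=C(\C)/C=C/c1ccccc1
F2 | step 18 | ethyl (1R,3aR,4R,5S,7aS)-3-ethyl-1,4,5,7-tetramethyl-5-[(1E,3E)-2-methyl-4-phenylbuta-1,3-dien-1-yl]-3a,4,5,7a-tetrahydro-1H-indene-4-carboxylate | CCC1=C[C@@H](C)[C@@H]2C(C)=C[C@](C)(/C=C(C)/C=C/c3ccccc3)[C@](C)(C(=O)OCC)[C@@H]12
F3 | step 18 | [(1R,3aR,4R,5S,7aS)-3-ethyl-1,4,5,7-tetramethyl-5-[(1E,3E)-2-methyl-4-phenylbuta-1,3-dien-1-yl]-3a,4,5,7a-tetrahydro-1H-inden-4-yl]methanol | CCC1=C[C@@H](C)[C@@H]2C(C)=C[C@](C)(/C=C(C)/C=C/c3ccccc3)[C@](C)(CO)[C@@H]12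
F4 | step 18 | (1R,3aR,4R,5S,7aS)-3-ethyl-1,4,5,7-tetramethyl-5-[(1E,3E)-2-methyl-4-phenylbuta-1,3-dien-1-yl]-3a,4,5,7a-tetrahydro-1H-indene-4-carbaldehyde | CCC1=C[C@@H](C)[C@@H]2C(C)=C[C@](C)(/C=C(C)/C=C/c3ccccc3)[C@](C)(C=O)[C@@H]12
F5 | step 6 | tert-butyl{[(2S,3E,5Z)-2,4-dimethyl-6-(4,4,5,5-tetramethyl-1,3,2-dioxaborolan-2-yl)hepta-3,5-dien-1-yl]oxy}dimethylsilane | CC(C)(C)[Si](C)(C)OC[C@@H](C)/C=C(\C)/C=C(\C)B1OC(C)(C)C(C)(C)O1
F6 | step 10 | (2S,3E)-2,4-dimethylhept-3-en-5-yn-1-ol | OC[C@@H](C)/C=C(\C)C#CC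
F7 | step 10 | (2S,3E)-2,4-dimethylhept-3-en-5-ynal | O=C[C@@H](C)/C=C(\C)C#CC
F8 | step 10 | (3S,4E)-1,1-dibromo-3,5-dimethylocta-1,4-dien-6-yne | BrC(Br)=C[C@@H](C)/C=C(\C)C#CC
F9 | step 10 | (4E,6S,7Z)-8-bromo-4,6-dimethyldeca-4,7-dien-2-yne | CC/C(Br)=C/[C@@H](C)/C=C(\C)C#CC
F10 | step 10 | (2Z,4S,5E)-2-ethyl-4,6-dimethylnona-2,5-dien-7-yn-1-ol | OC/C(CC)=C\[C@@H](C)/C=C(\C)C#CC
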